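## The problem

Ustusoic acid B (21) is a trans-fused drimane decalin (drimane numbering; α is the face opposite the angular C10 methyl). Ring A (C1–C5, C10) is a bare hydrocarbon with the C4 gem-dimethyl group, whereas ring B (C5–C10) holds everything else: the 6β-trienoyloxy group, the C7=C8 bond with the C12 aldehyde on C8, and C9 with its 9α-hydroxyl and the C11 carboxylic acid. Three fully substituted carbons, C4, C10 and C9, frame the ring fusion, so bonds to them must be made early or at an unhindered partner. Only C5 and C10 need absolute control: once the trans-decalin stands, the axial 10β- and 4β-methyl groups close the β face of ring B, so oxygen can reach C9 and hydride can reach a C6 ketone from the α face by substrate control. The same shielding forbids the reverse order at C9, because a carboxyl nucleophile added to a C9 ketone would enter α and leave the hydroxyl β; C11 must therefore sit on C9 before the oxygen arrives. The (2E,4E,6E)-trienoate, the γ-acyloxy enal and the tertiary α-hydroxy acid beside the aldehyde tolerate neither hydride, singlet oxygen, hydrogenation nor saponification, which forces late acylation and a non-hydrolytic release of the acid at the very end. The enabling feature is that ring B is a p-menthane: C5 carries C4 (a carbon with two methyl groups), C8 carries the C12 methyl, C9 is oxygenated and C7=C8 is unsaturated, which is (R)-carvone with its isopropenyl carbon as C4. Ring A then reduces to a three-carbon bridge C1–C2–C3 between C10 (the α'-carbon of carvone) and C4, and the C3–C4 bond can be made from a tertiary C4 radical generated at the isopropenyl group.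

## Retrosynthesis

**C11 ester, C12 oxidation level and the O6–acyl bond (21 ⇒ 20 ⇒ 19 ⇒ 16 + 17).** The acid is released last from the 2-(trimethylsilyl)ethyl ester 20, because fluoride cleaves this ester at silicon and not at the hindered acyl carbon, and spares the trienoate. The C12 aldehyde is traced to the C8 methyl of 19; C12 is the only hydrogen-bearing carbon at the substituted end of the C7=C8 bond (C9 has no hydrogen), so an allylic oxidation has one site. The trienoate is cut at the O6–acyl bond to diol 16 and the commercial acid 17. Acylating earlier would expose the triene to hydride and singlet oxygen. The forward reactions must discriminate the secondary 6β-hydroxyl from the tertiary 9α-hydroxyl and keep selenium dioxide off the triene.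

**C6–O and C9–O together (16 ⇒ 15 ⇒ 14 ⇒ 13).** The 6β-alcohol comes from α-face reduction of the enone 15, and 15 from the 6α,9α-endoperoxide 14 by base. Cutting both C–O bonds of 14 gives the homoannular diene ester 13. The neighbouring cuts are weaker: a carboxyl nucleophile on a C9 ketone gives the wrong C9 epimer, and enolate hydroxylation of an 11-oate would need a separate C6 oxidation. The cut removes two stereocentres and both ring B oxygens; the forward step needs α-face [4+2] addition in preference to ene reactions.

**C9–C11 (13 ⇒ 12 ⇒ 10).** The ester carbon is removed by retro-carbonylation to the dienyl triflate 12, which is the γ-enol derivative of enone 10. Because C10 is quaternary, 10 can enolise only towards C6, so a single dienolate and a single triflate are possible. This cut exposes the C9 ketone, which is the carvone carbonyl.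

**C2–CO2Me (10 ⇒ 8 ⇒ 7).** An ester is added back at C2 in the retrosynthetic sense. It is the price of making the ring closure polarity-matched and 6-endo, and it is excised by saponification and Barton decarboxylation, which also erases the C2 epimer mixture.

**C3–C4, the key cut (7 ⇒ 6).** Cutting C3–C4 opens ring A to the carvone derivative 6, in which C4 is the isopropenyl carbon and C3 the free CH2 of a 2-substituted acrylate. Cuts at C4–C5 or C1–C10 would destroy the carvone pattern. A cationic closure from the protonated isopropenyl group has no clean terminator and would not tolerate the enone. The radical version joins a tertiary radical to an unsubstituted terminus, which is the easy way to a quaternary carbon. The forward step must confine hydrogen-atom transfer to the isopropenyl group and close 6-endo.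

**C10–C1 and C10–CH3 (6 ⇒ 3 + 4 ⇒ 1).** Both bonds at C10 are enolate alkylations of (R)-carvone (1): methyl first (3), then the 2-(methoxycarbonyl)allyl unit from bromide 4. The second electrophile enters anti to the isopropenyl group, so this order puts the methyl cis and the three-carbon arm trans to C4, as the trans-decalin requires. C5 is bought with carvone.

## Roads not taken

**Alternative 1:** The cut is made at C6–O and C9–O of ring B at once. It leads through the endoperoxide A1 (2-(trimethylsilyl)ethyl 6α,9α-epidioxydrim-7-en-11-oate) to the diene ester A2 (2-(trimethylsilyl)ethyl drima-6,8-dien-11-oate). In the forward sense singlet oxygen adds across C6 and C9 of A2 from the α face, and base opens A1 by removing H6.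
- Merits: both ring B oxygens arrive in one operation, C9 is set by the C10 methyl, C6 arrives as a ketone ready for α-face reduction, and the fragmentation has only one possible direction.
- Weak points: the idea solves the oxidation pattern and not the skeleton. A2 has to be made, most plausibly by degrading a larger commercial terpenoid, where creating the 6,8-diene and the C11 ester would cost a sequence of its own. The ester-deactivated, tetrasubstituted C8=C9 end also gives the ene reaction at the C12 hydrogens a chance.
- Comparison: the two roads do not exclude each other. A2 and A1 are the same substances as 13 and 14, and step 8 is this reaction, so on the ring B oxygens they are equal. If A2 were reached from a terpenoid that already contains the decalin, this road would be the more certain one, because C4, C5 and C10 would be bought and no ring closed. The chosen plan sets against this that carvone delivers ketone 10, from which A2 follows in two steps, and needs no degradative adjustment of oxidation levels.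

**Alternative 2:** The cut is made at C7–C8 and C9–C10, opening ring B to the siloxydiene A4 (tert-butyldimethylsilyl enol ether of 1-acetyl-2,6,6-trimethylcyclohexene) and the chiral butenolide A5 ((5R)-5-menthyloxyfuran-2(5H)-one). The forward Diels–Alder reaction, endo and anti to the menthyloxy group, would give cycloadduct A3.
- Merits: it is convergent; ring B, C8, C9 and C10 are formed in one step; the auxiliary is cheap and gives absolute control. C11 and C12 arrive at their final oxidation levels, as lactone carbonyl and acetal. In this respect it is better than the chosen plan, which spends steps 6, 7 and 11 on these two carbons.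
- Weak points: A4 is a 1-vinyl-2,6,6-trimethylcyclohexene whose s-cis conformer is twisted by the gem-dimethyl group. The cycloaddition must create quaternary C10 beside quaternary C4 with a weak dienophile, and the forcing conditions this implies endanger the silyl enol ether, the acetal and the endo and facial selectivity. Afterwards C9 still carries hydrogen and needs α-hydroxylation on a cis-fused lactone, the C7=C8 bond must be introduced, C5 protonated to the trans fusion and C6 reduced.
- Comparison: the saving at C11 and C12 is largely used up by these corrections. The chosen plan sets against it that its quaternary carbons are made by enolate alkylation and by radical attack on a free CH2 terminus under mild conditions, and that its absolute configuration does not depend on a difficult cycloaddition.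

**Alternative 3:** The cut is made at C9–C10. The tethered α-ketoester A7 (2-(trimethylsilyl)ethyl 3-methyl-2-oxo-5-(2,6,6-trimethylcyclohex-1-enyl)pentanoate) would close ring B by a carbonyl–ene reaction on a chiral Cu(OTf)2/bis(oxazoline) complex of divalent copper. The C5=C10 alkene attacks the bound C9 ketone with loss of H6, giving A6 (2-(trimethylsilyl)ethyl 9α-hydroxydrim-5-en-11-oate, 8α-methyl epimer).
- Merits: the tertiary α-hydroxy ester at C9 is formed directly and catalytically from an achiral ring, with no auxiliary and no chiral pool. At C9 this is better than the chosen plan, which needs steps 6 to 8 for the same function.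
- Weak points: the new bond joins two fully substituted carbons, with a tetrasubstituted alkene as the ene donor inside a chelate. The catalyst has to control C9 and C10 together. Closure at C5 with hydrogen transfer from C1 or the C10 methyl is an open competing path. Downstream, the C5=C6 bond must be turned into 5α-H and 6β-O, the C7=C8 bond introduced at the saturated C8, and C12 oxidised.
- Comparison: the gain at C9 is paid for in ring B adjustments of about the same length as the chosen plan's steps 6 to 8. The chosen plan sets against it that C5 and C10 come from carvone and a well-known diastereoselective alkylation, and that no step joins two quaternary carbons.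

Key step: step 3

Assumption: the target is treated as the open hydroxy acid–aldehyde that is drawn; its ring–chain tautomer, the 12-hydroxy-11,12-olide, would form through the same final step and is not planned separately.

## Route

Step 1
Reactants: 1 (R)-(−)-carvone
Product: 3 6-methylcarvone (both C6 epimers), via carvone lithium enolate 2 (not isolated)
Conditions: LiN(iPr)2, THF, −78 °C; MeI, −78 → 0 °C
Reagents that add atoms: iodomethane, CI
Why: Kinetic deprotonation of the enone takes place at the α'-carbon and the cross-conjugated enolate is C-methylated (enolate alkylation); the new centre (future C10) forms as an epimer mixture, which does not matter because it is planarised again in step 2.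

Step 2
Reactants: 3 6-methylcarvone; 4 methyl 2-(bromomethyl)acrylate
Product: 6 methyl 2-{[(1S,6S)-1,3-dimethyl-2-oxo-6-(prop-1-en-2-yl)cyclohex-3-en-1-yl]methyl}prop-2-enoate, via 6-methylcarvone lithium enolate 5 (not isolated)
Conditions: LiN(iPr)2, THF, −78 °C; 4, −78 → −20 °C
Reagents that add atoms: none
Why: The tetrasubstituted α'-enolate is alkylated by the allylic bromide (SN2 or addition–elimination, same product) on the face anti to the neighbouring isopropenyl group, the usual 1,2-induction in carvone dialkylation; this fixes C10 with the methyl cis and the acrylate arm trans to C4.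

Step 3
Reactants: 6 methyl 2-{[(1S,6S)-1,3-dimethyl-2-oxo-6-(prop-1-en-2-yl)cyclohex-3-en-1-yl]methyl}prop-2-enoate
Product: 7 methyl 9-oxo-11-nordrim-7-ene-2-carboxylate (C2 epimers)
Conditions: Fe(acac)3 (30 mol %), PhSiH3, EtOH/(CH2OH)2 (5:1), 60 °C
Reagents that add atoms: none
Why: Fe(acac)3 and PhSiH3 in ethanol form an iron hydride that transfers a hydrogen atom to the CH2 of the isopropenyl group, the most electron-rich of the three alkenes, giving the tertiary C4 radical. This nucleophilic radical adds to C3, the free terminus of the electron-poor 2-substituted acrylate, forming C3–C4 and closing ring A in the 6-endo-trig mode; the α-ester radical at C2 is reduced by divalent iron to the enolate and protonated by the solvent. The closest known reaction type is the iron-catalysed hydrogen-atom-transfer reductive olefin coupling (radical conjugate addition of an alkene-derived tertiary radical to an acrylate), used here intramolecularly. No stereocentre of the target is created: C4 carries two methyl groups, C2 forms as an epimer mixture under protonation control and is removed in step 5, and C5 and C10 are already fixed. Because the two reacting arms are trans on ring B they meet only when both are equatorial, so only the trans-decalin can form. The step needs hydrogen-atom transfer at the isopropenyl group and not at the enone or acrylate, which alkene polarity secures, and 6-endo over 5-exo closure, which the acrylate secures because attack at its free CH2 gives a stabilised tertiary α-ester radical whereas 5-exo attack would give a primary radical between quaternary carbons.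

Step 4
Reactants: 7 methyl 9-oxo-11-nordrim-7-ene-2-carboxylate
Product: 8 9-oxo-11-nordrim-7-ene-2-carboxylic acid (C2 epimers)
Conditions: LiOH, THF/MeOH/H2O, rt; then aq. HCl
Reagents that add atoms: lithium hydroxide, [Li+].[OH-]
Why: Saponification of an unhindered secondary methyl ester; the enone has no enolisable α'-position (C10 is quaternary) and both C2 epimers are carried on.

Step 5
Reactants: 8 9-oxo-11-nordrim-7-ene-2-carboxylic acid
Product: 10 11-nordrim-7-en-9-one, via Barton ester 9 (not isolated)
Conditions: 1-hydroxypyridine-2(1H)-thione, DCC, DMAP (cat.), CH2Cl2, 0 °C → rt, dark; then t-BuSH, hν (tungsten lamp), PhH, rt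
Reagents that add atoms: none
Why: Barton reductive decarboxylation: the thiohydroxamate ester fragments in a radical chain to CO2 and the secondary C2 radical, which takes hydrogen from t-BuSH; C2 becomes a methylene group so both epimers converge, and the remote enone is out of reach of the radical.

Step 6
Reactants: 10 11-nordrim-7-en-9-one
Product: 12 11-nordrima-6,8-dien-9-yl trifluoromethanesulfonate, via lithium dienolate 11 (not isolated)
Conditions: LiN(iPr)2, THF, −78 → 0 °C; PhNTf2, −78 °C → rt
Reagents that add atoms: N-phenylbis(trifluoromethanesulfonimide), O=S(=O)(N(c1ccccc1)S(=O)(=O)C(F)(F)F)C(F)(F)F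
Why: With C10 quaternary the only acidic position of the enone is γ (C6), so deprotonation gives a single linear dienolate and O-sulfonylation gives the homoannular dienyl triflate; this γ-enolisation and triflation is established for 2,6,6-trisubstituted cyclohex-2-enones.

Step 7
Reactants: 12 11-nordrima-6,8-dien-9-yl trifluoromethanesulfonate
Product: 13 2-(trimethylsilyl)ethyl drima-6,8-dien-11-oate
Conditions: Pd(OAc)2 (cat.), dppp (cat.), CO (1 atm), Me3SiCH2CH2OH, Et3N, DMF, 60 °C
Reagents that add atoms: carbon monoxide, [C-]#[O+]; 2-(trimethylsilyl)ethanol, C[Si](C)(C)CCO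
Why: Palladium-catalysed alkoxycarbonylation of an alkenyl triflate (oxidative addition to zerovalent palladium, CO insertion, alcoholysis of the acylpalladium), a reaction type established for hindered cyclohexenyl triflates; it installs C11 directly as a fluoride-labile ester.

Step 8
Reactants: 13 2-(trimethylsilyl)ethyl drima-6,8-dien-11-oate
Product: 15 2-(trimethylsilyl)ethyl 9α-hydroxy-6-oxodrim-7-en-11-oate, via 6α,9α-endoperoxide 14 (not isolated)
Conditions: O2, tetraphenylporphyrin (cat.), hν (visible), CH2Cl2, −20 °C; then Et3N, 0 °C → rt
Reagents that add atoms: oxygen, O=O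
Why: Singlet oxygen adds [4+2] to the s-cis-locked diene from the α face, because the axial 10β- and 4β-methyl groups block the β face, which sets the C9–O bond α; Kornblum–DeLaMare fragmentation then removes H6, the only hydrogen on a peroxide carbon, giving the 6-ketone and the 9α-hydroxyl with C7=C8 in place.

Step 9
Reactants: 15 2-(trimethylsilyl)ethyl 9α-hydroxy-6-oxodrim-7-en-11-oate
Product: 16 2-(trimethylsilyl)ethyl 6β,9α-dihydroxydrim-7-en-11-oate
Conditions: NaBH4, CeCl3·7H2O, MeOH, −78 → −20 °C
Reagents that add atoms: none
Why: Luche 1,2-reduction of the enone; hydride reaches C6 from the α face, opposite the axial 10β- and 4β-methyl groups, giving the axial 6β-alcohol, and the hindered ester is untouched at low temperature.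

Step 10
Reactants: 16 2-(trimethylsilyl)ethyl 6β,9α-dihydroxydrim-7-en-11-oate; 17 (2E,4E,6E)-octa-2,4,6-trienoic acid
Product: 19 2-(trimethylsilyl)ethyl 9α-hydroxy-6β-[(2E,4E,6E)-octa-2,4,6-trienoyloxy]drim-7-en-11-oate, via mixed anhydride 18 (not isolated)
Conditions: 17, 2,4,6-Cl3C6H2COCl, Et3N, THF, rt; then 16, DMAP, PhMe, rt
Reagents that add atoms: none
Why: Yamaguchi esterification: the mixed anhydride passes the trienoyl group through the acylpyridinium to the secondary allylic 6β-hydroxyl, while the tertiary, ester-flanked 9α-hydroxyl is too hindered to react; the all-E triene has sp3 hydrogens only on its remote terminal methyl, so deconjugation is not expected.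

Step 11
Reactants: 19 2-(trimethylsilyl)ethyl 9α-hydroxy-6β-[(2E,4E,6E)-octa-2,4,6-trienoyloxy]drim-7-en-11-oate
Product: 20 2-(trimethylsilyl)ethyl 9α-hydroxy-6β-[(2E,4E,6E)-octa-2,4,6-trienoyloxy]-12-oxodrim-7-en-11-oate
Conditions: SeO2, 1,4-dioxane, 80 °C
Reagents that add atoms: selenium dioxide, O=[Se]=O
Why: Selenium dioxide allylic oxidation (ene reaction, [2,3]-sigmatropic shift, further oxidation of the allylic alcohol) acts at the more substituted end of C7=C8, where C12 is the only hydrogen-bearing carbon, and gives the enal; the ester-conjugated, electron-poor triene is much less reactive in the electrophilic ene step.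

Step 12
Reactants: 20 2-(trimethylsilyl)ethyl 9α-hydroxy-6β-[(2E,4E,6E)-octa-2,4,6-trienoyloxy]-12-oxodrim-7-en-11-oate
Product: 21 ustusoic acid B
Conditions: Bu4NF, THF, 0 °C; then aq. NH4Cl
Reagents that add atoms: none
Why: Fluoride attacks silicon of the 2-(trimethylsilyl)ethyl ester and triggers β-elimination to ethylene, Me3SiF and the carboxylate; the cleavage does not involve the hindered acyl carbon and leaves the trienoate, the enal and all stereocentres untouched.

## Compound list

1 | (R)-(−)-carvone, (5R)-2-methyl-5-(prop-1-en-2-yl)cyclohex-2-en-1-one | CC1=CC[C@H](CC1=O)C(C)=C | starting material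
2 | carvone lithium enolate (cross-conjugated, O–C1=C6) | C1C=C(C)C(O[Li])=C[C@@H]1C(C)=C | intermediate
3 | 6-methylcarvone, (5R)-2,6-dimethyl-5-(prop-1-en-2-yl)cyclohex-2-en-1-one, 6S (trans) and 6R (cis) epimers, C6 left undefined | C1C=C(C)C(=O)C(C)[C@@H]1C(C)=C | intermediate
4 | methyl 2-(bromomethyl)acrylate | C=C(CBr)C(=O)OC | starting material
5 | 6-methylcarvone lithium enolate (O–C1=C6) | C1C=C(C)C(O[Li])=C(C)[C@@H]1C(C)=C | intermediate
6 | methyl 2-{[(1S,6S)-1,3-dimethyl-2-oxo-6-(prop-1-en-2-yl)cyclohex-3-en-1-yl]methyl}prop-2-enoate (methyl cis, acrylate arm trans to isopropenyl) | C1C=C(C)C(=O)[C@@](C)(CC(=C)C(=O)OC)[C@@H]1C(C)=C | intermediate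
7 | methyl 9-oxo-11-nordrim-7-ene-2-carboxylate (5α-H, 10β-methyl; both C2 epimers, C2 left undefined) | C1C=C(C)C(=O)[C@@]2(C)CC(C(=O)OC)CC(C)(C)[C@H]12 | intermediate
8 | 9-oxo-11-nordrim-7-ene-2-carboxylic acid (both C2 epimers, C2 left undefined) | C1C=C(C)C(=O)[C@@]2(C)CC(C(=O)O)CC(C)(C)[C@H]12 | intermediate
9 | Barton ester, 2-thioxopyridin-1(2H)-yl 9-oxo-11-nordrim-7-ene-2-carboxylate (C2 left undefined) | C1C=C(C)C(=O)[C@@]2(C)CC(C(=O)ON3C=CC=CC3=S)CC(C)(C)[C@H]12 | intermediate
10 | 11-nordrim-7-en-9-one (5α-H, 10β-methyl) | C1C=C(C)C(=O)[C@@]2(C)CCCC(C)(C)[C@H]12 | intermediate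
11 | lithium 11-nordrima-6,8-dien-9-olate | C1=CC(C)=C(O[Li])[C@@]2(C)CCCC(C)(C)[C@H]12 | intermediate
12 | 11-nordrima-6,8-dien-9-yl trifluoromethanesulfonate | C1=CC(C)=C(OS(=O)(=O)C(F)(F)F)[C@@]2(C)CCCC(C)(C)[C@H]12 | intermediate
13 | 2-(trimethylsilyl)ethyl drima-6,8-dien-11-oate | C1=CC(C)=C(C(=O)OCC[Si](C)(C)C)[C@@]2(C)CCCC(C)(C)[C@H]12 | intermediate
14 | 2-(trimethylsilyl)ethyl 6α,9α-epidioxydrim-7-en-11-oate | O1O[C@H]2C=C(C)[C@]1(C(=O)OCC[Si](C)(C)C)[C@@]3(C)CCCC(C)(C)[C@H]23 | intermediate
15 | 2-(trimethylsilyl)ethyl 9α-hydroxy-6-oxodrim-7-en-11-oate | O=C1C=C(C)[C@](O)(C(=O)OCC[Si](C)(C)C)[C@@]2(C)CCCC(C)(C)[C@H]12 | intermediate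
16 | 2-(trimethylsilyl)ethyl 6β,9α-dihydroxydrim-7-en-11-oate | O[C@@H]1C=C(C)[C@](O)(C(=O)OCC[Si](C)(C)C)[C@@]2(C)CCCC(C)(C)[C@H]12 | intermediate
17 | (2E,4E,6E)-octa-2,4,6-trienoic acid | C/C=C/C=C/C=C/C(=O)O | starting material
18 | (2E,4E,6E)-octa-2,4,6-trienoic 2,4,6-trichlorobenzoic anhydride | C/C=C/C=C/C=C/C(=O)OC(=O)c1c(Cl)cc(Cl)cc1Cl | intermediate
19 | 2-(trimethylsilyl)ethyl 9α-hydroxy-6β-[(2E,4E,6E)-octa-2,4,6-trienoyloxy]drim-7-en-11-oate | C/C=C/C=C/C=C/C(=O)O[C@@H]1C=C(C)[C@](O)(C(=O)OCC[Si](C)(C)C)[C@@]2(C)CCCC(C)(C)[C@H]12 | intermediate
20 | 2-(trimethylsilyl)ethyl 9α-hydroxy-6β-[(2E,4E,6E)-octa-2,4,6-trienoyloxy]-12-oxodrim-7-en-11-oate | C/C=C/C=C/C=C/C(=O)O[C@@H]1C=C(C=O)[C@](O)(C(=O)OCC[Si](C)(C)C)[C@@]2(C)CCCC(C)(C)[C@H]12 | intermediate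
21 | ustusoic acid B, 9α-hydroxy-6β-[(2E,4E,6E)-octa-2,4,6-trienoyloxy]-12-oxodrim-7-en-11-oic acid | C/C=C/C=C/C=C/C(=O)O[C@@H]1C=C(C=O)[C@](O)(C(=O)O)[C@@]2(C)CCCC(C)(C)[C@H]12 | target

## Step count and least certain steps

Total: 12 steps, all in one line from 1 (4 and 17 are purchased). Longest linear sequence: 12 steps.

**Step 3 (key step).** The likely failure is loss of chemoselectivity in the hydrogen-atom transfer: the iron hydride may reduce the enone or the acrylate, or the C4 radical may be quenched to the isopropyl compound before it closes the ring. The fallback generates the same radical without a metal hydride. From 6, Markovnikov addition of HBr (HBr in AcOH, 0 °C) to the isopropenyl group, the most basic alkene, should give the tertiary bromide methyl 2-{[6-(2-bromopropan-2-yl)-1,3-dimethyl-2-oxocyclohex-3-en-1-yl]methyl}prop-2-enoate F1. Bu3SnH and AIBN in benzene at 80 °C under slow addition then abstract bromine, and the C4 radical closes ring A 6-endo to return to 7.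

**Step 8.** The likely failure is competition of the ene reaction (at the C12 or C5 hydrogens) with cycloaddition at the ester-deactivated, tetrasubstituted diene terminus. The fallback brings in the two oxygens separately. From 13, 1,6-reduction with [(Ph3P)CuH]6 should give 2-(trimethylsilyl)ethyl drim-7-en-11-oate F3. Its enolate (KN(SiMe3)2, THF, −78 °C) is hydroxylated with 2-(phenylsulfonyl)-3-phenyloxaziridine anti to the C10 methyl to give 2-(trimethylsilyl)ethyl 9α-hydroxydrim-7-en-11-oate F4. Allylic oxidation of the C6 methylene with dirhodium tetrakis(caprolactamate), Rh2(cap)4, and t-BuOOH returns to 15.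

**Step 7.** The likely failure is slow alcoholysis of the crowded acylpalladium, flanked by quaternary C10 and the C8 methyl, so that reduction of the triflate or catalyst decay takes over. The fallback captures the acyl group with a small nucleophile and forms the ester at oxygen. From 12, carbonylation with Pd(OAc)2, dppp, CO, KOAc and water in DMSO should give drima-6,8-dien-11-oic acid F2. Mitsunobu esterification (Me3SiCH2CH2OH, PPh3, DIAD), in which the hindered carboxylate acts as the nucleophile, returns to 13.

**Step 11.** The likely failure is oxidation beyond C12: attack on the terminal allylic methyl of the trienoate, over-oxidation, or ionisation of the allylic ester in hot selenous acid. The fallback oxidises before the triene is present. From 16, TESCl and imidazole in DMF should give the 6β-triethylsilyl ether F6. SeO2 in dioxane then gives the 12-aldehyde F7, and AcOH/THF/H2O removes the silyl group to give 2-(trimethylsilyl)ethyl 6β,9α-dihydroxy-12-oxodrim-7-en-11-oate F8. Yamaguchi acylation with 17, as in step 10, returns to 20.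

**Step 10.** The likely failure is incomplete acyl transfer to the axial 6β-hydroxyl, which lies between two 1,3-diaxial methyl groups, with trichlorobenzoylation as a side path. The fallback acylates with a small reagent and builds the triene on the molecule. From 16, diethylphosphonoacetic acid and DCC (via the phosphonoketene) should give the phosphonoacetate 2-(trimethylsilyl)ethyl 6β-[(diethoxyphosphoryl)acetoxy]-9α-hydroxydrim-7-en-11-oate F5. A Horner–Wadsworth–Emmons reaction with (2E,4E)-hexa-2,4-dienal (LiCl, DBU, MeCN) returns to 19.

## Further compounds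

F1 | step 3 | methyl 2-{[6-(2-bromopropan-2-yl)-1,3-dimethyl-2-oxocyclohex-3-en-1-yl]methyl}prop-2-enoate (configuration as in 6) | C1C=C(C)C(=O)[C@@](C)(CC(=C)C(=O)OC)[C@@H]1C(C)(C)Br
F2 | step 7 | drima-6,8-dien-11-oic acid | C1=CC(C)=C(C(=O)O)[C@@]2(C)CCCC(C)(C)[C@H]12
F3 | step 8 | 2-(trimethylsilyl)ethyl drim-7-en-11-oate (9α-H) | C1C=C(C)[C@H](C(=O)OCC[Si](C)(C)C)[C@@]2(C)CCCC(C)(C)[C@H]12
F4 | step 8 | 2-(trimethylsilyl)ethyl 9α-hydroxydrim-7-en-11-oate | C1C=C(C)[C@](O)(C(=O)OCC[Si](C)(C)C)[C@@]2(C)CCCC(C)(C)[C@H]12
F5 | step 10 | 2-(trimethylsilyl)ethyl 6β-[(diethoxyphosphoryl)acetoxy]-9α-hydroxydrim-7-en-11-oate | CCOP(=O)(OCC)CC(=O)O[C@@H]1C=C(C)[C@](O)(C(=O)OCC[Si](C)(C)C)[C@@]2(C)CCCC(C)(C)[C@H]12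
F6 | step 11 | 2-(trimethylsilyl)ethyl 9α-hydroxy-6β-(triethylsilyloxy)drim-7-en-11-oate | CC[Si](CC)(CC)O[C@@H]1C=C(C)[C@](O)(C(=O)OCC[Si](C)(C)C)[C@@]2(C)CCCC(C)(C)[C@H]12
F7 | step 11 | 2-(trimethylsilyl)ethyl 9α-hydroxy-12-oxo-6β-(triethylsilyloxy)drim-7-en-11-oate | CC[Si](CC)(CC)O[C@@H]1C=C(C=O)[C@](O)(C(=O)OCC[Si](C)(C)C)[C@@]2(C)CCCC(C)(C)[C@H]12
F8 | step 11 | 2-(trimethylsilyl)ethyl 6β,9α-dihydroxy-12-oxodrim-7-en-11-oate | O[C@@H]1C=C(C=O)[C@](O)(C(=O)OCC[Si](C)(C)C)[C@@]2(C)CCCC(C)(C)[C@H]12
A1 | alternative 1 | 2-(trimethylsilyl)ethyl 6α,9α-epidioxydrim-7-en-11-oate | O1O[C@H]2C=C(C)[C@]1(C(=O)OCC[Si](C)(C)C)[C@@]3(C)CCCC(C)(C)[C@H]23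
A2 | alternative 1 | 2-(trimethylsilyl)ethyl drima-6,8-dien-11-oate | C1=CC(C)=C(C(=O)OCC[Si](C)(C)C)[C@@]2(C)CCCC(C)(C)[C@H]12
A3 | alternative 2 | endo, anti cycloadduct, 6-(tert-butyldimethylsilyloxy)drim-5-ene fused at C8–C9 to the 12-menthyloxy-11,12-olide | CC(C)(C)[Si](C)(C)OC1=C2C(C)(C)CCC[C@]2(C)[C@@H]3C(=O)O[C@@H](O[C@@H]4C[C@H](C)CC[C@H]4C(C)C)[C@@H]3C1
A4 | alternative 2 | tert-butyldimethyl{[1-(2,6,6-trimethylcyclohex-1-en-1-yl)ethenyl]oxy}silane | CC1=C(C(=C)O[Si](C)(C)C(C)(C)C)C(C)(C)CCC1
A5 | alternative 2 | (5R)-5-[(1R,2S,5R)-menthyloxy]furan-2(5H)-one | O=C1O[C@@H](O[C@@H]2C[C@H](C)CC[C@H]2C(C)C)C=C1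
A6 | alternative 3 | 2-(trimethylsilyl)ethyl 9α-hydroxydrim-5-en-11-oate (8α-methyl epimer) | C1=C2C(C)(C)CCC[C@]2(C)[C@@](O)(C(=O)OCC[Si](C)(C)C)[C@H](C)C1
A7 | alternative 3 | 2-(trimethylsilyl)ethyl 3-methyl-2-oxo-5-(2,6,6-trimethylcyclohex-1-en-1-yl)pentanoate (C3 configured as C8 of A6) | CC1=C(CC[C@@H](C)C(=O)C(=O)OCC[Si](C)(C)C)C(C)(C)CCC1
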